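## Retrosynthetic overview
1. The last bond is the central C–C bond of the (2Z,4E)-diene. It is made by Suzuki coupling of the ring A E-alkenylboronate 7 with the Z-alkenyl iodide 20.
2. The key bond joins the carbinol carbon to the quaternary oxirane carbon. The oxirane carbon of ring B acts as a carbanion (oxiranyllithium 18, from reductive C–S cleavage of sulfonyl oxirane 17) and adds to β-iodoenal 10. Both carbons are natural electrophiles.
3. The ring B carbocycle comes from arene 11. It is oxidised to quinone 12. Sulfinate addition then marks and activates the future quaternary carbon (14). Asymmetric nucleophilic epoxidation (15) and oxirane-directed double reduction (16) follow.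
4. Ring A comes from Shi epoxidation of geranyl acetate and cationic epoxide–alkene cyclisation, followed by CH2OAc → CHO → E-CH=CH–Bpin.
5. Ring order: ring A closes in step 2, the ring B carbocycle is present from the start, and the oxirane closes in step 10.

In step 10, whichever enantiomer of diisopropyl tartrate delivers the (1R,6S)-oxirane 15 is used.

## Fragment A (ring A boronate)

Step 1
Reactants: 1 geranyl acetate
Product: 2 (2E)-5-[(2R)-3,3-dimethyloxiran-2-yl]-3-methylpent-2-en-1-yl acetate
Conditions: D-fructose-derived Shi ketone (30 mol %), KHSO5 (as 2KHSO5·KHSO4·K2SO4), K2CO3, Bu4NHSO4, MeCN/CH2(OMe)2/aq Na2B4O7 buffer, 0 °C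
Reagents that add atoms: potassium peroxymonosulfate, [K+].[O-]S(=O)(=O)OO
Why: Shi asymmetric epoxidation, in which the chiral dioxirane attacks the electron-rich 6,7-alkene (the 2,3-alkene is deactivated by the allylic acetate) through the spiro transition state and sets the (R)-oxirane carbon that becomes the ring A carbinol.

Step 2
Reactants: 2 (R)-6,7-epoxygeranyl acetate
Product: 3 [(1S,5R)-5-hydroxy-2,6,6-trimethylcyclohex-2-en-1-yl]methyl acetate
Conditions: ZrCl4 (0.3 equiv), CH2Cl2, −20 to 0 °C
Reagents that add atoms: none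
Why: Lewis-acid epoxide-initiated cationic cyclisation through a chair transition state, in which the secondary C–O bond is untouched (R retained), the E-alkene places CH2OAc equatorial and so cis to OH (sets 1S), and the tertiary cation loses a ring proton to give the endocyclic alkene.

Step 3
Reactants: 3 hydroxy acetate
Product: 4 [(1S,5R)-5-hydroxy-2,6,6-trimethylcyclohex-2-en-1-yl]methanol
Conditions: K2CO3 (10 mol %), MeOH, rt
Reagents that add atoms: none
Why: Base-catalysed transesterification removes the acetate without touching either stereocentre or the alkene.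

Step 4
Reactants: 4 diol
Product: 5 (1S,5R)-5-hydroxy-2,6,6-trimethylcyclohex-2-ene-1-carbaldehyde
Conditions: TEMPO (10 mol %), PhI(OAc)2 (1.1 equiv), CH2Cl2, 0 °C to rt
Reagents that add atoms: none
Why: Oxoammonium (TEMPO) oxidation takes the primary alcohol in preference to the hindered secondary carbinol next to CMe2, and the nearly neutral medium avoids epimerisation or conjugation of the β,γ-unsaturated aldehyde.

Step 5
Reactants: 5 hydroxy aldehyde; 6 2-(dichloromethyl)-4,4,5,5-tetramethyl-1,3,2-dioxaborolane
Product: 7 2-{(E)-2-[(1S,5R)-5-hydroxy-2,6,6-trimethylcyclohex-2-en-1-yl]ethenyl}-4,4,5,5-tetramethyl-1,3,2-dioxaborolane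
Conditions: CrCl2 (8 equiv), LiI (4 equiv), THF, rt
Reagents that add atoms: none
Why: Takai–Utimoto olefination, in which the geminal dichromium boryl reagent adds to the aldehyde and eliminates to the E-alkenylboronate under non-basic conditions that tolerate the free OH and the epimerisable centre.

## Fragment B (β-iodoenal)

Step 6
Reactants: 8 ethyl but-2-ynoate
Product: 9 ethyl (2Z)-3-iodobut-2-enoate
Conditions: NaI, AcOH, 115 °C
Reagents that add atoms: sodium iodide, [Na+].[I-]
Why: Conjugate hydroiodination of an ynoate, in which iodide adds to the β-carbon and the allenolate is protonated anti to it, so I and CO2Et end up cis (Z).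

Step 7
Reactants: 9 Z-iodo ester
Product: 10 (2Z)-3-iodobut-2-enal
Conditions: i-Bu2AlH (1.05 equiv), CH2Cl2, −78 °C; MeOH, aq potassium sodium tartrate; used at once, kept cold and dark
Reagents that add atoms: none
Why: Partial ester reduction, in which the tetrahedral aluminium hemiacetal survives at −78 °C and collapses only on quench, so the aldehyde is obtained with the Z geometry intact.

## Fragment C (ring B) and assembly

Step 8
Reactants: 11 (2,5-dimethoxyphenyl)methanol
Product: 12 2-(hydroxymethyl)cyclohexa-2,5-diene-1,4-dione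
Conditions: (NH4)2Ce(NO3)6 (2.2 equiv), MeCN/H2O, 0 °C
Reagents that add atoms: water, O
Why: Oxidative demethylation of a hydroquinone dimethyl ether by the one-electron oxidant gives the quinone and leaves the primary alcohol alone.

Step 9
Reactants: 12 hydroxymethylquinone
Product: 14 2-(hydroxymethyl)-5-(4-methylbenzenesulfonyl)cyclohexa-2,5-diene-1,4-dione, via sulfonylhydroquinone 13 (not isolated)
Conditions: sodium p-toluenesulfinate (1.0 equiv), AcOH, MeCN/H2O, rt; then PhI(OAc)2 (1.05 equiv), 0 °C
Reagents that add atoms: sodium p-toluenesulfinate, Cc1ccc(cc1)S(=O)[O-].[Na+]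
Why: Conjugate addition of a sulfinic acid to a quinone followed by re-oxidation, in which the CH2OH group hydrogen-bonds to and activates its neighbouring carbonyl, whose β-carbon on the unsubstituted alkene is the position para to CH2OH, so the sulfonyl group lands on the future quaternary carbon.

Step 10
Reactants: 14 sulfonylquinone
Product: 15 (1R,6S)-4-(hydroxymethyl)-1-(4-methylbenzenesulfonyl)-7-oxabicyclo[4.1.0]hept-3-ene-2,5-dione
Conditions: Ph3COOH (1.5 equiv), NaN(SiMe3)2 (2.2 equiv), diisopropyl tartrate (1.2 equiv, enantiomer giving 15), 4 Å MS, toluene, −60 °C; aq NH4Cl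
Reagents that add atoms: trityl hydroperoxide, OOC(c1ccccc1)(c1ccccc1)c1ccccc1
Why: Tartrate-mediated Weitz–Scheffer nucleophilic epoxidation, in which the sodium alkoxide of CH2OH anchors the quinone to the chiral tartrate–peroxide aggregate, the peroxide adds to the CH carbon that is β to both the sulfonyl group and a carbonyl, and the stabilised carbanion closes on O–O, so only the sulfonyl-bearing alkene reacts and both oxirane carbons are set on one face.

Step 11
Reactants: 15 sulfonyl epoxyquinone
Product: 16 (1S,2S,5R,6S)-4-(hydroxymethyl)-1-(4-methylbenzenesulfonyl)-7-oxabicyclo[4.1.0]hept-3-ene-2,5-diol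
Conditions: i-Bu2AlH (5 equiv), THF, −78 °C; aq potassium sodium tartrate
Reagents that add atoms: none
Why: Oxirane-directed 1,2-reduction, in which aluminium hydride bound to the oxirane oxygen delivers hydride to both flanking carbonyls from the oxirane face (the other face of C2 is also shielded by the sulfonyl group), so both new carbinols are trans to the oxirane and cis to each other.

Step 12
Reactants: 16 triol
Product: 17 (1R,2S,5R,6S)-2,5-bis[(tert-butyldimethylsilyl)oxy]-4-{[(tert-butyldimethylsilyl)oxy]methyl}-1-(4-methylbenzenesulfonyl)-7-oxabicyclo[4.1.0]hept-3-ene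
Conditions: TBSOTf (4 equiv), 2,6-lutidine (6 equiv), CH2Cl2, −20 to 0 °C
Reagents that add atoms: tert-butyldimethylsilyl triflate, CC(C)(C)[Si](C)(C)OS(=O)(=O)C(F)(F)F
Why: Silyl ether formation under non-nucleophilic weakly basic conditions never generates a free alkoxide, so the trans-hydroxy sulfonyl oxirane cannot undergo epoxide migration with loss of sulfinate, and no stereocentre changes (the C1 descriptor changes only through CIP ranking).

Step 13
Reactants: 17 tris-silylated sulfonyl oxirane; 10 (2Z)-3-iodobut-2-enal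
Product: 19 (1S,2Z)-1-[(1S,2S,5R,6S)-2,5-bis[(tert-butyldimethylsilyl)oxy]-4-{[(tert-butyldimethylsilyl)oxy]methyl}-7-oxabicyclo[4.1.0]hept-3-en-1-yl]-3-iodobut-2-en-1-ol, via oxiranyllithium 18 (not isolated)
Conditions: LiC10H8 (2.1 equiv), THF, −100 °C, 2 min; then 10 (1.5 equiv), −100 to −78 °C; aq NH4Cl
Reagents that add atoms: none
Why: Proposed new method: two single-electron transfers to the aryl sulfone cleave the C–S bond (closest known types are the reductive lithiation of glycosyl and other α-alkoxy aryl sulfones and the tin–lithium or sulfoxide–lithium exchange routes to oxiranyllithiums, which add to aldehydes with retention) to give a cis-fused oxiranyllithium that cannot invert and whose β-elimination would need an impossibly strained alkylidene oxirane, so this reversed-polarity oxirane carbon adds 1,2 to the enal with retention, and lithium bridging the oxirane and aldehyde oxygens, with the alkenyl group turned towards the small oxirane C–H flank and away from the neighbouring OTBS, favours the (S)-carbinol.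

Step 14
Reactants: 19 silylated coupling product
Product: 20 (1S,2S,5R,6S)-4-(hydroxymethyl)-1-[(1S,2Z)-1-hydroxy-3-iodobut-2-en-1-yl]-7-oxabicyclo[4.1.0]hept-3-ene-2,5-diol
Conditions: HF·pyridine, excess pyridine, THF, 0 °C to rt
Reagents that add atoms: none
Why: Buffered fluoride desilylation removes all three TBS groups without base (no epoxide migration) and before the acid-sensitive dienyl carbinol exists, leaving all stereocentres and the Z-iodoalkene unchanged.

Step 15
Reactants: 20 Z-alkenyl iodide tetraol; 7 E-alkenylboronate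
Product: 21 (1R,2S,5R,6S)-4-(hydroxymethyl)-1-{(1S,2Z,4E)-1-hydroxy-5-[(1S,5R)-5-hydroxy-2,6,6-trimethylcyclohex-2-en-1-yl]-3-methylpenta-2,4-dien-1-yl}-7-oxabicyclo[4.1.0]hept-3-ene-2,5-diol (target)
Conditions: Pd(dppf)Cl2 (5 mol %), K3PO4 (2 equiv), THF/H2O (degassed), rt
Reagents that add atoms: none
Why: Suzuki–Miyaura coupling proceeds with retention at both sp2 carbons, giving the (2Z,4E)-diene, and the mild phosphate base at room temperature leaves the oxirane and the five free hydroxyls untouched.

## Compound list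
1 | geranyl acetate | CC(=O)OC/C=C(C)/CCC=C(C)C | starting material
2 | (2E)-5-[(2R)-3,3-dimethyloxiran-2-yl]-3-methylpent-2-en-1-yl acetate | CC(=O)OC/C=C(C)/CC[C@H]1OC1(C)C | intermediate
3 | [(1S,5R)-5-hydroxy-2,6,6-trimethylcyclohex-2-en-1-yl]methyl acetate (OH and CH2OAc cis) | CC1=CC[C@@H](O)C(C)(C)[C@H]1COC(C)=O | intermediate
4 | [(1S,5R)-5-hydroxy-2,6,6-trimethylcyclohex-2-en-1-yl]methanol | CC1=CC[C@@H](O)C(C)(C)[C@H]1CO | intermediate
5 | (1S,5R)-5-hydroxy-2,6,6-trimethylcyclohex-2-ene-1-carbaldehyde | CC1=CC[C@@H](O)C(C)(C)[C@H]1C=O | intermediate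
6 | 2-(dichloromethyl)-4,4,5,5-tetramethyl-1,3,2-dioxaborolane | ClC(Cl)B1OC(C)(C)C(C)(C)O1 | starting material
7 | 2-{(E)-2-[(1S,5R)-5-hydroxy-2,6,6-trimethylcyclohex-2-en-1-yl]ethenyl}-4,4,5,5-tetramethyl-1,3,2-dioxaborolane | CC1=CC[C@@H](O)C(C)(C)[C@H]1/C=C/B2OC(C)(C)C(C)(C)O2 | intermediate
8 | ethyl but-2-ynoate | CCOC(=O)C#CC | starting material
9 | ethyl (2Z)-3-iodobut-2-enoate | I/C(C)=C\C(=O)OCC | intermediate
10 | (2Z)-3-iodobut-2-enal | I/C(C)=C\C=O | intermediate
11 | (2,5-dimethoxyphenyl)methanol | COc1ccc(OC)c(CO)c1 | starting material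
12 | 2-(hydroxymethyl)cyclohexa-2,5-diene-1,4-dione | O=C1C=CC(=O)C(CO)=C1 | intermediate
13 | 2-(hydroxymethyl)-5-(4-methylbenzenesulfonyl)benzene-1,4-diol | Cc1ccc(cc1)S(=O)(=O)c1cc(O)c(CO)cc1O | intermediate
14 | 2-(hydroxymethyl)-5-(4-methylbenzenesulfonyl)cyclohexa-2,5-diene-1,4-dione | Cc1ccc(cc1)S(=O)(=O)C1=CC(=O)C(CO)=CC1=O | intermediate
15 | (1R,6S)-4-(hydroxymethyl)-1-(4-methylbenzenesulfonyl)-7-oxabicyclo[4.1.0]hept-3-ene-2,5-dione | Cc1ccc(cc1)S(=O)(=O)[C@]12O[C@H]1C(=O)C(CO)=CC2=O | intermediate
16 | (1S,2S,5R,6S)-4-(hydroxymethyl)-1-(4-methylbenzenesulfonyl)-7-oxabicyclo[4.1.0]hept-3-ene-2,5-diol (both OH trans to the oxirane) | Cc1ccc(cc1)S(=O)(=O)[C@]12O[C@H]1[C@H](O)C(CO)=C[C@@H]2O | intermediate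
17 | (1R,2S,5R,6S)-tris-TBS ether of 16 (same spatial arrangement) | Cc1ccc(cc1)S(=O)(=O)[C@]12O[C@H]1[C@H](O[Si](C)(C)C(C)(C)C)C(CO[Si](C)(C)C(C)(C)C)=C[C@@H]2O[Si](C)(C)C(C)(C)C | intermediate
18 | oxiranyllithium: 17 with Li in place of the sulfonyl group, configuration retained | [Li][C@]12O[C@H]1[C@H](O[Si](C)(C)C(C)(C)C)C(CO[Si](C)(C)C(C)(C)C)=C[C@@H]2O[Si](C)(C)C(C)(C)C | intermediate
19 | (1S,2Z)-1-[(1S,2S,5R,6S)-2,5-bis(TBSO)-4-(TBSOCH2)-7-oxabicyclo[4.1.0]hept-3-en-1-yl]-3-iodobut-2-en-1-ol | I/C(C)=C\[C@H](O)[C@]12O[C@H]1[C@H](O[Si](C)(C)C(C)(C)C)C(CO[Si](C)(C)C(C)(C)C)=C[C@@H]2O[Si](C)(C)C(C)(C)C | intermediate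
20 | (1S,2S,5R,6S)-4-(hydroxymethyl)-1-[(1S,2Z)-1-hydroxy-3-iodobut-2-en-1-yl]-7-oxabicyclo[4.1.0]hept-3-ene-2,5-diol | I/C(C)=C\[C@H](O)[C@]12O[C@H]1[C@H](O)C(CO)=C[C@@H]2O | intermediate
21 | (1R,2S,5R,6S)-4-(hydroxymethyl)-1-{(1S,2Z,4E)-1-hydroxy-5-[(1S,5R)-5-hydroxy-2,6,6-trimethylcyclohex-2-en-1-yl]-3-methylpenta-2,4-dien-1-yl}-7-oxabicyclo[4.1.0]hept-3-ene-2,5-diol | CC1=CC[C@@H](O)C(C)(C)[C@H]1/C=C/C(C)=C\[C@H](O)[C@]12O[C@H]1[C@H](O)C(CO)=C[C@@H]2O | target

The C1 descriptor of the bicycle alternates between R and S in 15–21 only because CIP ranks change. The spatial arrangement is the same throughout.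

## Step count and risks
Total steps: 15. Longest linear sequence: 8 (steps 8–15).

**Step 13** (capture of the short-lived oxiranyllithium by the fragile β-iodoenal, and the carbinol diastereoselectivity). The fallback sets out from 17 and ester 9 and comes back at 19. Ester 9 is converted with MeNH(OMe)·HCl and AlMe3 into (2Z)-3-iodo-N-methoxy-N-methylbut-2-enamide F1. Oxiranyllithium 18, made from 17 as before, is acylated by this more robust electrophile to give the oxiranyl (Z)-β-iodoalkenyl ketone F2. Zn(BH4)2 in Et2O at −30 °C then chelates the ketone and oxirane oxygens and delivers hydride from the face away from the oxirane CH carbon, giving the (S)-carbinol 19. The carbinol centre is then set by a chelation-controlled reduction and not in the C–C bond formation.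

**Step 10** (enantioselectivity on a very electrophilic sulfonylquinone). The fallback sets out from 14 and comes back at 15. Plain Weitz–Scheffer epoxidation (t-BuOOH, DBU, CH2Cl2, −20 °C) gives 15 together with the enantiomer of 15 F3. Kinetic resolution follows with a lipase (chosen from a commercial panel to leave 15 untouched) and vinyl acetate in t-BuOMe. It acetylates the primary alcohol of the unwanted antipode to the acetate of the enantiomer of 15 F4, which is removed by chromatography. Unreacted 15 goes on to step 11.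

**Step 11** (facial sense of the double reduction). The fallback sets out from 15 and comes back at 16. NaBH4/CeCl3·7H2O in MeOH at −78 °C attacks anti to the oxirane C–O bonds and gives the all-cis triol F5, with both ring OH groups syn to the oxirane. Threefold Mitsunobu reaction (PPh3, DIAD, chloroacetic acid) inverts both secondary carbinols and esterifies the primary one, giving the tris(chloroacetate) F6. i-Bu2AlH at −78 °C cleaves the esters reductively without free alkoxide and gives 16.

## Further compounds
F1 | step 13 | (2Z)-3-iodo-N-methoxy-N-methylbut-2-enamide | I/C(C)=C\C(=O)N(C)OC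
F2 | step 13 | (2Z)-1-[2,5-bis(TBSO)-4-(TBSOCH2)-7-oxabicyclo[4.1.0]hept-3-en-1-yl]-3-iodobut-2-en-1-one, ring configuration as in 19 | I/C(C)=C\C(=O)[C@]12O[C@H]1[C@H](O[Si](C)(C)C(C)(C)C)C(CO[Si](C)(C)C(C)(C)C)=C[C@@H]2O[Si](C)(C)C(C)(C)C
F3 | step 10 | enantiomer of 15, (1S,6R) | Cc1ccc(cc1)S(=O)(=O)[C@@]12O[C@@H]1C(=O)C(CO)=CC2=O
F4 | step 10 | primary acetate of the enantiomer of 15 | Cc1ccc(cc1)S(=O)(=O)[C@@]12O[C@@H]1C(=O)C(COC(C)=O)=CC2=O
F5 | step 11 | C2,C5-bis-epimer of 16 (both ring OH syn to the oxirane) | Cc1ccc(cc1)S(=O)(=O)[C@]12O[C@H]1[C@@H](O)C(CO)=C[C@H]2O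
F6 | step 11 | tris(chloroacetate) of 16 | Cc1ccc(cc1)S(=O)(=O)[C@]12O[C@H]1[C@H](OC(=O)CCl)C(COC(=O)CCl)=C[C@@H]2OC(=O)CCl
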